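**Plan**

Target numbering: OH on C1 and C2, Br on C3, C4 and C6, CH3 on C5; the molecule has no stereocentre, so no stereochemistry has to be set.
Retrosynthesis: the C3–Br and C4–Br bonds are cut first (bromination of an activated catechol), the two hydroxyls are then masked as methyl ethers, and the adjacent C5–CH3 and C6–Br bonds are cut together.
That last cut rests on one feature: CH3 and Br sit on neighbouring ring carbons C5 and C6, and C6 is flanked by the oxygen-bearing C1. This is the pattern an aryne across C5/C6 with an alkoxy group beside it leaves when a carbon nucleophile enters at the remote carbon and a bromine electrophile at the carbon next to oxygen.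
Forward: 4-bromo-1,2-dimethoxybenzene 1, MeMgBr 2 and 1,2-dibromotetrachloroethane 3 are joined in one flask through aryllithium 4, aryne 5 and arylmagnesium 6 to give 3-bromo-1,2-dimethoxy-4-methylbenzene 7; BBr3 frees catechol 8 and Br2 fills the two open ring positions to give the target 9.
The benzene ring is bought with 1; no ring is formed in the route.

Key step: step 1

Remark: lithium 2,2,6,6-tetramethylpiperidide (LiTMP) is used as a preformed THF solution, made separately from 2,2,6,6-tetramethylpiperidine and n-BuLi.

**Step 1**
Reactants: 1 4-bromo-1,2-dimethoxybenzene; 2 methylmagnesium bromide; 3 1,2-dibromo-1,1,2,2-tetrachloroethane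
Product: 7 3-bromo-1,2-dimethoxy-4-methylbenzene, via (6-bromo-2,3-dimethoxyphenyl)lithium 4 (not isolated), via 3,4-didehydro-1,2-dimethoxybenzene 5 (not isolated), via (2,3-dimethoxy-6-methylphenyl)magnesium bromide 6 (not isolated)
Conditions: LiTMP (1.2 equiv), THF, −78 °C, 30 min; MeMgBr (3 equiv), −78 → 40 °C; then (BrCl2C)2 (4 equiv), −20 °C → rt
Reagents that add atoms: methylmagnesium bromide C[Mg]Br; 1,2-dibromo-1,1,2,2-tetrachloroethane BrC(Cl)(Cl)C(Cl)(Cl)Br
Why: The hindered amide removes the C3–H of 1, the one proton flanked by Br and OCH3, to give aryllithium 4, which on warming expels metal bromide to form the 3-alkoxyaryne 5; MeMgBr then adds across the strained triple bond (aryne carbomagnesiation) and the arylmagnesium 6 so formed is brominated by 3 with loss of tetrachloroethene. The closest known reaction type is the regioselective addition of organomagnesium and organolithium reagents to 3-alkoxyarynes and 2-alkoxy-3,4-pyridynes followed by electrophilic quench of the ortho-metalated product. Two selectivities are needed: deprotonation at the single position between Br and OCH3, secured by the combined acidifying effect of both groups, and delivery of methyl to the aryne carbon remote from oxygen (C4 of 1, the future C5 of the target). The second is secured by the inductively withdrawing methoxy group beside the triple bond, which distorts the aryne so that the remote carbon is the electrophilic end and places the developing carbanion next to oxygen (C3 of 1, the future C6), where magnesium is also chelated. No ring is closed and no stereocentre is created; the excess of 2 is meant to outcompete the poorly nucleophilic amide and the aryl anions 4 and 6 for the aryne.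

**Step 2**
Reactants: 7 3-bromo-1,2-dimethoxy-4-methylbenzene
Product: 8 3-bromo-4-methylbenzene-1,2-diol
Conditions: BBr3 (3 equiv), CH2Cl2, −78 °C → rt; ice/H2O work-up under argon
Reagents that add atoms: none
Why: Lewis-acid ether cleavage, in which BBr3 coordinates each methoxy oxygen and bromide removes the methyl group by SN2 attack, is a standard aryl methyl ether demethylation that leaves the aryl bromide and the ring methyl untouched.

**Step 3**
Reactants: 8 3-bromo-4-methylbenzene-1,2-diol
Product: 9 3,4,6-tribromo-5-methylbenzene-1,2-diol
Conditions: Br2 (2.1 equiv), AcOH, 10 °C → rt, dark; aq. Na2S2O4 work-up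
Reagents that add atoms: bromine BrBr
Why: Electrophilic aromatic bromination of a catechol should be fast at the two remaining ring positions, one para and one ortho to a hydroxyl, and since these are the only free sites twofold substitution can give only 9, while the reductive work-up returns any ortho-quinone to the catechol.

**Compound list**

1 | 4-bromo-1,2-dimethoxybenzene | COc1ccc(Br)cc1OC | starting material
2 | methylmagnesium bromide | C[Mg]Br | starting material
3 | 1,2-dibromo-1,1,2,2-tetrachloroethane | BrC(Cl)(Cl)C(Cl)(Cl)Br | starting material
4 | (6-bromo-2,3-dimethoxyphenyl)lithium | COc1ccc(Br)c([Li])c1OC | intermediate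
5 | 3,4-didehydro-1,2-dimethoxybenzene | COC1=C(OC)C#CC=C1 | intermediate
6 | (2,3-dimethoxy-6-methylphenyl)magnesium bromide | COc1ccc(C)c([Mg]Br)c1OC | intermediate
7 | 3-bromo-1,2-dimethoxy-4-methylbenzene | COc1ccc(C)c(Br)c1OC | intermediate
8 | 3-bromo-4-methylbenzene-1,2-diol | Cc1ccc(O)c(O)c1Br | intermediate
9 | 3,4,6-tribromo-5-methylbenzene-1,2-diol | Cc1c(Br)c(O)c(O)c(Br)c1Br | target

Total step count: 3
Longest linear sequence: 3 steps (1 → 7 → 8 → 9)

**Steps most likely to fail**

Risk 1, step 1 (aryne carbobromination). The aryne 5 may be captured by the amide base or by the aryl anions 4 and 6 faster than by the methyl reagent, giving arylamine and biaryl by-products, and the methyl transfer itself may be sluggish. The fallback gives up the aryne and uses the same acidic C–H of 1 to carry a silicon placeholder. Setting out from 1, LiTMP with Me3SiCl already present (THF, −78 °C, in situ quench) should trap aryllithium 4 before it loses bromide and give (6-bromo-2,3-dimethoxyphenyl)trimethylsilane F1. Bromine–lithium exchange (n-BuLi, THF, −78 °C) followed by MeI should give (2,3-dimethoxy-6-methylphenyl)trimethylsilane F2. Ipso-bromodesilylation (Br2, CH2Cl2, 0 °C), favoured at the silicon-bearing carbon by the beta-silicon effect, then replaces silicon by bromine and returns to the route at 7.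

Risk 2, step 3 (dibromination of the free catechol). Bromine may act as an oxidant on the catechol, so that ortho-quinone formation, HBr addition to the quinone and incomplete second substitution give a mixture of oxidation levels. The fallback carries the oxidation through on purpose. Setting out from 8, excess Br2 in AcOH followed by HNO3 should funnel the material to 3,4,6-tribromo-5-methylcyclohexa-3,5-diene-1,2-dione F3. This quinone is purified by crystallisation and reduced with Na2S2O4 (EtOAc/H2O), coming back to the route at 9.

Risk 3, step 2 (ether cleavage). Demethylation may stall at a monomethyl ether, and the electron-rich catechol may be lost by air oxidation while it is liberated and isolated. The fallback reverses the order of the last two operations. Setting out from 7, Br2 with catalytic FeBr3 (CH2Cl2, dark) should fill both free ring positions at the ether stage and give 1,2,4-tribromo-5,6-dimethoxy-3-methylbenzene F4. BBr3 (CH2Cl2, −78 °C → rt) then releases the electron-poor, oxidation-resistant catechol directly and rejoins the route at 9.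

**Further compounds**

F1 | step 1 | (6-bromo-2,3-dimethoxyphenyl)trimethylsilane | COc1ccc(Br)c([Si](C)(C)C)c1OC
F2 | step 1 | (2,3-dimethoxy-6-methylphenyl)trimethylsilane | COc1ccc(C)c([Si](C)(C)C)c1OC
F3 | step 3 | 3,4,6-tribromo-5-methylcyclohexa-3,5-diene-1,2-dione | CC1=C(Br)C(=O)C(=O)C(Br)=C1Br
F4 | step 2 | 1,2,4-tribromo-5,6-dimethoxy-3-methylbenzene | COc1c(Br)c(Br)c(C)c(Br)c1OC
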